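**Assumption:** the target has no stereocentre and no stereogenic double bond, so "single enantiomer" is taken to mean the one structure drawn. The carbinol centre that appears in the aldol adduct is made racemic and is destroyed two steps later.

## Retrosynthetic overview

- Ester C–O: the alcohol half is tyrosol, carried with its phenol masked as a benzyl ether; the acyl half is grown on the tyrosol oxygen, starting as a plain acetate.
- Key C–C disconnection: C2–C3 of the docosanoyl chain, made by a crossed aldol of the acetate's lithium enolate (two carbons) with icosanal (twenty carbons, from icosan-1-ol).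
- The aldol hydroxyl is removed by dehydration to the 2-enoate; one final hydrogenation saturates C2=C3 and frees the phenol.
- Rings: none is formed. The only ring, the para-disubstituted benzene, comes in with tyrosol.

## Route

**Step 1**
Reactants: 1 4-(2-hydroxyethyl)phenol (tyrosol)
Product: 2 2-[4-(benzyloxy)phenyl]ethanol
Conditions: BnBr (1.05 equiv), K2CO3 (1.5 equiv), acetone, reflux, 12 h
Reagents that add atoms: benzyl bromide, BrCc1ccccc1
Why: Williamson ether synthesis in which K2CO3 deprotonates only the phenol (pKa about 10) and not the primary alcohol (pKa about 16), so benzylation is selective for the aryl oxygen.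

**Step 2**
Reactants: 2 2-[4-(benzyloxy)phenyl]ethanol
Product: 3 2-[4-(benzyloxy)phenyl]ethyl acetate
Conditions: Ac2O (1.5 equiv), Et3N (2 equiv), DMAP (5 mol%), CH2Cl2, 0 °C → rt
Reagents that add atoms: acetic anhydride, CC(=O)OC(C)=O
Why: DMAP-catalysed acylation of an unhindered primary alcohol is essentially quantitative and installs C1 and C2 of the future docosanoyl chain.

**Step 3**
Reactants: 4 icosan-1-ol
Product: 5 icosanal
Conditions: PhI(OAc)2 (1.1 equiv), TEMPO (10 mol%), CH2Cl2, rt; filter through silica and use at once
Reagents that add atoms: none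
Why: TEMPO/PhI(OAc)2 oxidation (oxoammonium-mediated) of a primary alcohol stops at the aldehyde under anhydrous, near-neutral conditions without over-oxidation to the acid.

**Step 4**
Reactants: 3 2-[4-(benzyloxy)phenyl]ethyl acetate (1.2 equiv); 5 icosanal (1.0 equiv)
Product: 7 racemic 2-[4-(benzyloxy)phenyl]ethyl 3-hydroxydocosanoate, via lithium enolate 6 (not isolated)
Conditions: LiN(iPr)2 (LDA, commercial solution, 1.2 equiv), THF, −78 °C, add 3, 45 min; then 5 in THF, −78 → −40 °C; AcOH quench
Reagents that add atoms: none
Why: Directed crossed aldol addition in which the ester is converted completely to its lithium enolate at −78 °C before the aldehyde, the only electrophile, is added, so the C2–C3 bond forms without self-condensation; the new C3 carbinol centre is formed as a racemate, which does not matter because it is removed in step 5.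

**Step 5**
Reactants: 7 racemic 2-[4-(benzyloxy)phenyl]ethyl 3-hydroxydocosanoate
Product: 9 2-[4-(benzyloxy)phenyl]ethyl (2E)-docos-2-enoate, via β-mesyloxy ester 8 (not isolated)
Conditions: MsCl (1.5 equiv), Et3N (3 equiv), CH2Cl2, 0 °C, 1 h; then DBU (3 equiv), 0 °C → rt
Reagents that add atoms: none
Why: Mesylation followed by DBU-promoted E1cB elimination of the β-mesyloxy ester gives the conjugated (E)-enoate, and alkene geometry or position is of no consequence since the alkene is hydrogenated next.

**Step 6**
Reactants: 9 2-[4-(benzyloxy)phenyl]ethyl (2E)-docos-2-enoate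
Product: 10 2-(4-hydroxyphenyl)ethyl docosanoate
Conditions: H2 (1 atm), 10% Pd/C, EtOAc/THF (1:1), 35 °C
Reagents that add atoms: none
Why: Heterogeneous catalytic hydrogenation on Pd/C saturates the conjugated alkene and hydrogenolyses the benzyl aryl ether in one operation, while the homobenzylic ester C–O bond and the arene are untouched; no stereocentre remains.

## Compound list

1 | 4-(2-hydroxyethyl)phenol (tyrosol) | OCCc1ccc(O)cc1 | starting material
2 | 2-[4-(benzyloxy)phenyl]ethanol | OCCc1ccc(OCc2ccccc2)cc1 | intermediate
3 | 2-[4-(benzyloxy)phenyl]ethyl acetate | CC(=O)OCCc1ccc(OCc2ccccc2)cc1 | intermediate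
4 | icosan-1-ol | CCCCCCCCCCCCCCCCCCCCO | starting material
5 | icosanal | CCCCCCCCCCCCCCCCCCCC=O | intermediate
6 | lithium enolate of 3 (lithium 1-{2-[4-(benzyloxy)phenyl]ethoxy}ethen-1-olate) | [Li+].C=C([O-])OCCc1ccc(OCc2ccccc2)cc1 | intermediate (not isolated)
7 | racemic 2-[4-(benzyloxy)phenyl]ethyl 3-hydroxydocosanoate | CCCCCCCCCCCCCCCCCCCC(O)CC(=O)OCCc1ccc(OCc2ccccc2)cc1 | intermediate
8 | racemic 2-[4-(benzyloxy)phenyl]ethyl 3-(methanesulfonyloxy)docosanoate | CCCCCCCCCCCCCCCCCCCC(OS(C)(=O)=O)CC(=O)OCCc1ccc(OCc2ccccc2)cc1 | intermediate (not isolated)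
9 | 2-[4-(benzyloxy)phenyl]ethyl (2E)-docos-2-enoate | CCCCCCCCCCCCCCCCCCC/C=C/C(=O)OCCc1ccc(OCc2ccccc2)cc1 | intermediate
10 | 2-(4-hydroxyphenyl)ethyl docosanoate | CCCCCCCCCCCCCCCCCCCCCC(=O)OCCc1ccc(O)cc1 | target

## Summary

Total step count: 6.
Longest linear sequence: 5 (steps 1, 2, 4, 5, 6; step 3 is a one-step side branch).

## Steps most likely to fail, with fallbacks

**Step 4 (aldol).** Icosanal may crystallise out of THF at −78 °C, and a strongly basic lithium enolate can enolise the aldehyde or let the ester self-condense. The fallback is a Reformatsky reaction, and it sets out from 2. Acylation of 2 with bromoacetyl bromide and pyridine in CH2Cl2 at 0 °C gives 2-[4-(benzyloxy)phenyl]ethyl bromoacetate F1. Zn dust (activated with Me3SiCl) in refluxing THF turns this into the bromozinc ester enolate F2. F2 adds in the same flask to icosanal 5, which stays dissolved in the warm solvent and is not enolised by the weakly basic zinc enolate. Aqueous NH4Cl work-up gives the aldol adduct, and the route is rejoined at 7.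

**Step 5 (dehydration).** Base can trigger retro-aldol cleavage of 7, or the elimination may stop short. The fallback makes the alkene directly by olefination, and it sets out from 2. Coupling of 2 with diethylphosphonoacetic acid (DCC, DMAP, CH2Cl2) gives 2-[4-(benzyloxy)phenyl]ethyl (diethoxyphosphoryl)acetate F3. A Horner–Wadsworth–Emmons reaction of F3 with icosanal 5 under Masamune–Roush conditions (LiCl, DBU, MeCN/THF, rt) gives the (E)-enoate, so the aldol adduct and its dehydration are both bypassed. The route is rejoined at 9.

**Step 6 (double-duty hydrogenation).** The waxy substrate is poorly soluble, and traces of sulfur or amine from step 5 can poison Pd/C so that the debenzylation stalls. The fallback separates the two tasks, and it sets out from 9. Homogeneous hydrogenation with RhCl(PPh3)3 and H2 in toluene/EtOH reduces only the C=C bond and gives 2-[4-(benzyloxy)phenyl]ethyl docosanoate F4. The benzyl aryl ether of F4 is then cleaved with BCl3 and pentamethylbenzene in CH2Cl2 at −78 °C; this Lewis-acid debenzylation with a cation scavenger leaves the alkyl ester alone. The route is rejoined at 10.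

## Further compounds

F1 | step 4 | 2-[4-(benzyloxy)phenyl]ethyl bromoacetate | BrCC(=O)OCCc1ccc(OCc2ccccc2)cc1
F2 | step 4 | bromozinc ester enolate (Reformatsky reagent) of F1 | Br[Zn]CC(=O)OCCc1ccc(OCc2ccccc2)cc1
F3 | step 5 | 2-[4-(benzyloxy)phenyl]ethyl (diethoxyphosphoryl)acetate | CCOP(=O)(OCC)CC(=O)OCCc1ccc(OCc2ccccc2)cc1
F4 | step 6 | 2-[4-(benzyloxy)phenyl]ethyl docosanoate | CCCCCCCCCCCCCCCCCCCCCC(=O)OCCc1ccc(OCc2ccccc2)cc1
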